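# Proposed total synthesis of CNP0268255.2 by a carvone-based oxy-Cope ring expansion

Atom labels C1–C15 follow the germacrane numbering of the target in every intermediate (C1–C10 ring, C11–C13 lactone carbons, C14 on C10, C15 on C4); β is the face of C14 in the target.

## The problem

The target is a heliangolide. Its cyclodecane ring carries a trans-1,10-oxirane, a Z-trisubstituted C4=C5 alkene between two allylic C–O bonds (C3–OH, C6–O), a trans-fused α-methylene-γ-lactone at C6/C7 and a (2S,3S)-2,3-epoxy-2-methylbutanoate at O8. The ten-membered ring resists direct closure, and a ring-closing event would also have to make the cis C4=C5 bond with control. Six ring stereocentres must be set: the contiguous C6–C7–C8 triad, the remote C3 carbinol and the C1/C10 oxirane. No rigid framework relays stereochemistry between them, so control must come from chirality transfer or from attack on the outer face of a medium ring. The methylene lactone is a Michael acceptor, both oxiranes are acid-labile, the 1,10-oxirane can be opened transannularly by O3, and the 1,5-diene precursors cyclise with acid. The endgame must therefore be close to neutral, and O3 and O8 must be told apart.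

The feature that opens the structure is the relation of C6 to the E C1=C10 bond. Along the ring, C6(O)–C7–C8–C9–C10=C1 is a 5-en-1-one at the ketone level of C6, which is the retron of an oxy-Cope rearrangement. Re-forming C6–C1 contracts the carbocycle to a cyclohexene ring C1–C6. In that ring the awkward 4Z alkene is simply the ring double bond and C3–O is an allylic oxygen, which is the carveol skeleton. C8 is the terminus of the migrating vinyl group, so its configuration can be written by the chair transition state.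

## Retrosynthesis

**29 ⇒ 28 ⇒ 27 ⇒ 21 + 25.** The last bonds cut are the O3–Si bond, the two oxirane C–O bonds at C1/C10 and the O8–acyl bond. The most fragile groups are thus installed last. Epoxidation is placed after esterification and before release of O3, because a free allylic 3-OH would steer peracid to C4=C5. The precursors are the 8-hydroxy dienolide 21 and the small epoxy acid 25. The forward steps must acylate a hindered alcohol without base damage and epoxidise one face of C1=C10 only.

**21 ⇒ 19 ⇒ 18 ⇒ 16.** The C8–O bond is traced to a C8–Si bond (oxidation with retention), the lactone C12–O6 bond to oxidation of diol 18, and the C6–H bond to reduction of ketone 16. Silicon is preferred to an ether at C8 for two reasons. An alkoxy group would sit β to the enolate formed in the key step and would be expelled. O8 is also γ to C12 and would compete with O6 for the lactone. A carbon-bound silyl group is inert to both problems and keeps O8 masked until the 6,12-olide is closed. The forward steps need hydride delivery to the outer face of C6 and a C–Si oxidation that spares the methylene lactone.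

**16 ⇒ 5 + 12 (key).** Cut C6–C7 (carbonyl addition) and C8–C9 ([3,3] shift), and re-form C1–C6. Against a macrocyclisation at any single bond, this cut replaces ring closure by ring expansion and inherits the Z alkene. It creates the E C1=C10 bond and C8 in one chair transition state and leaves C7 to a protonation. The precursors are the carvone-derived cyclohexenone 5 (ten carbons, C3 already set) and the achiral dienylstannane 12 (C7, C8, C11–C13 and the latent O8). The forward reaction must give trans 1,2-addition, a chair rearrangement and kinetic C-protonation.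

**5 ⇒ 4 ⇒ 3 ⇒ 2 ⇒ 1.** The C6 carbonyl comes from oxidation of the only allylic ring methylene of silyl ether 4. The C3–O bond, trans to the isopropenyl group, comes from carvone oxide 2 by Wharton transposition to trans-carveol 3. The epoxidation of carvone supplies the trans relation directly, which a carbonyl reduction would not. Because the transposition exchanges the roles of the two ring methylenes, (S)-carvone 1 is the correct enantiomer.

**12 ⇒ 11 ⇒ 10 + 8 ⇒ 9, 6 + 7.** Cut Sn–C (syn-hydrostannation of enyne 11), the sp–sp2 C–C bond (Sonogashira coupling of bromide 10 with silylalkyne 8), the ketal on O12 and the Si–C(sp) bond. Hydrostannation sets tin trans to silicon, which later makes the silyl group equatorial in the chair. The benzyl group on silicon is the fluoride-labile trigger for the later oxidation.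

**25 ⇒ 24 ⇒ 23 ⇒ 22.** The acid is traced to epoxy alcohol 24, made by asymmetric epoxidation of angelyl alcohol 23 from methyl angelate 22. The Z geometry fixes the relative configuration and the tartrate fixes the absolute configuration.

## Roads not taken

**Alternative 1:** cut C6–C7 and the lactone C–O bond. The forward key step is an intramolecular Nozaki–Hiyama–Kishi (Barbier-type) allylation of the Z-enal by the 2-(bromomethyl)enoate in the acyclic bromo aldehyde A1 (CrCl2), followed by lactonisation. This is the route most chemists would draw first. It needs a long linear synthesis of a chain with two remote stereocentres and a geometrically labile Z-enal. It closes the ten-membered ring under high dilution. It must set C6 and C7 relative to C8 in a flexible transition state. The chosen plan takes the Z alkene from a cyclohexene, needs no dilution and sets C8 by chirality transfer.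

**Alternative 2:** cut C4=C5. The forward key step is ring-closing metathesis of the lactone triene A2 with a second-generation Grubbs catalyst. A trisubstituted alkene between two oxygenated allylic carbons in a ten-membered ring is among the poorest metathesis cases. The catalyst gives no handle on Z geometry, and the methylene lactone and C1=C10 are competing alkenes. In the chosen plan no alkene geometry is created at C4=C5 at all.

**Alternative 3:** cut at the oxidation level of C3/C6. The Z-ene-1,4-dioxygen unit would be carried as a 2,5-bridged 3-methylfuran, the furanophane A3. The forward key step is oxidative opening of the furan to the Z-enedione, followed by reduction of both carbonyls. The furanophane still needs a macrocyclisation. C3 and C6 would both be set by reductions with no control element, and the oxidant must spare C1=C10. The chosen plan buys C3 from carvone and sets C6 by a single reduction next to defined centres.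

Key step: step 9

## Route

Assumption: the 1,2-addition in step 9 places the new alkenyl group trans to the C1 isopropenyl group, as is usual for 6-substituted cyclohex-2-enones.

Step 1
Reactants: 1 (S)-(+)-carvone
Product: 2 (1S,4S,6S)-1-methyl-4-(prop-1-en-2-yl)-7-oxabicyclo[4.1.0]heptan-2-one
Conditions: 30% H2O2, NaOH (aq, cat.), MeOH, 0 °C
Reagents that add atoms: hydrogen peroxide OO
Why: Weitz–Scheffer epoxidation of the enone; hydroperoxide adds axially, anti to the isopropenyl group, so the oxirane forms trans to it, the known outcome for carvone.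

Step 2
Reactants: 2 (1S,4S,6S)-1-methyl-4-(prop-1-en-2-yl)-7-oxabicyclo[4.1.0]heptan-2-one
Product: 3 (1S,5R)-2-methyl-5-(prop-1-en-2-yl)cyclohex-2-en-1-ol (trans-carveol)
Conditions: N2H4·H2O, AcOH (cat.), MeOH, 0 °C to rt
Reagents that add atoms: none
Why: Wharton transposition of the epoxy ketone: the hydrazone fragments with loss of N2, the carbonyl carbon becomes the alkene CH and the former β C–O bond is untouched, so the hydroxyl (future O3) stays trans to the isopropenyl group.

Step 3
Reactants: 3 (1S,5R)-2-methyl-5-(prop-1-en-2-yl)cyclohex-2-en-1-ol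
Product: 4 tert-butyldimethyl{[(1S,5R)-2-methyl-5-(prop-1-en-2-yl)cyclohex-2-en-1-yl]oxy}silane
Conditions: TBSCl, imidazole, DMF, rt
Reagents that add atoms: tert-butyldimethylsilyl chloride CC(C)(C)[Si](C)(C)Cl
Why: Standard silylation; the TBS ether withstands chromium oxidants, organolithium, KH and peracid and can be removed last under buffered fluoride.

Step 4
Reactants: 4 tert-butyldimethyl{[(1S,5R)-2-methyl-5-(prop-1-en-2-yl)cyclohex-2-en-1-yl]oxy}silane
Product: 5 (4S,6R)-4-[(tert-butyldimethylsilyl)oxy]-3-methyl-6-(prop-1-en-2-yl)cyclohex-2-en-1-one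
Conditions: CrO3, 3,5-dimethylpyrazole, CH2Cl2, −20 °C
Reagents that add atoms: chromium trioxide O=[Cr](=O)=O
Why: Allylic C–H oxidation at the only allylic ring methylene (future C6), the other allylic ring position being the silyloxy carbon; no stereocentre is touched and the non-basic medium avoids epimerisation at C1 or conjugation of the isopropenyl group.

Step 5
Reactants: 6 benzylchlorodimethylsilane; 7 ethynylmagnesium bromide
Product: 8 benzyl(ethynyl)dimethylsilane
Conditions: THF, 0 °C to rt
Reagents that add atoms: none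
Why: Substitution at silicon by the acetylide Grignard reagent; the two acetylene carbons become C8 and C7.

Step 6
Reactants: 9 2-bromoprop-2-en-1-ol
Product: 10 2-bromo-3-[(2-methoxypropan-2-yl)oxy]prop-1-ene
Conditions: 2-methoxypropene, PPTS (cat.), CH2Cl2, 0 °C
Reagents that add atoms: 2-methoxypropene COC(C)=C
Why: Acid-catalysed addition of the alcohol to the enol ether gives the mixed acetone ketal (MOP ether), which has no stereocentre, cannot migrate between alkoxides, tolerates MeLi and KH and is released during the reduction in step 10.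

Step 7
Reactants: 10 2-bromo-3-[(2-methoxypropan-2-yl)oxy]prop-1-ene; 8 benzyl(ethynyl)dimethylsilane
Product: 11 benzyl(3-{[(2-methoxypropan-2-yl)oxy]methyl}but-3-en-1-yn-1-yl)dimethylsilane
Conditions: PdCl2(PPh3)2 (cat.), CuI (cat.), i-Pr2NH, THF, 40 °C
Reagents that add atoms: none
Why: Sonogashira coupling of a vinyl bromide with a terminal silylalkyne; this joins C7 to C11.

Step 8
Reactants: 11 benzyl(3-{[(2-methoxypropan-2-yl)oxy]methyl}but-3-en-1-yn-1-yl)dimethylsilane
Product: 12 benzyl[(1E)-3-{[(2-methoxypropan-2-yl)oxy]methyl}-2-(tributylstannyl)buta-1,3-dien-1-yl]dimethylsilane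
Conditions: Bu3SnH, PdCl2(PPh3)2 (cat.), THF, 0 °C to rt
Reagents that add atoms: tributyltin hydride CCCC[SnH](CCCC)CCCC
Why: Palladium-catalysed syn-hydrostannation of a silylalkyne; hydrogen goes to the silicon-bearing carbon and tin to the remote one, so tin and silicon end up trans, which is the geometry needed for an equatorial silyl group in step 9.

Step 9
Reactants: 12 benzyl[(1E)-3-{[(2-methoxypropan-2-yl)oxy]methyl}-2-(tributylstannyl)buta-1,3-dien-1-yl]dimethylsilane; 5 (4S,6R)-4-[(tert-butyldimethylsilyl)oxy]-3-methyl-6-(prop-1-en-2-yl)cyclohex-2-en-1-one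
Product: 16 (2Z,4S,6E,9R,10S)-9-[benzyl(dimethyl)silyl]-4-[(tert-butyldimethylsilyl)oxy]-10-{3-[(2-methoxypropan-2-yl)oxy]prop-1-en-2-yl}-3,7-dimethylcyclodeca-2,6-dien-1-one, via dienyllithium 13 (not isolated), via divinyl carbinol 14 (not isolated), via potassium enolate 15 (not isolated)
Conditions: MeLi, THF, −78 °C; add 5, −78 °C; MeOH (1 equiv); KH, 18-crown-6, 0 to 25 °C; AcOH, −78 °C
Reagents that add atoms: none
Why: Tin–lithium exchange gives 13 with retention, and its 1,2-addition to the C6 carbonyl of 5 anti to the adjacent C1 isopropenyl group gives the trans-divinyl alkoxide (14 after the methanol quench). As its potassium/18-crown-6 salt, 14 undergoes the anionic oxy-Cope rearrangement, whose closest precedent is the ring expansion of trans-1,2-divinylcyclohexanols to (E)-cyclodec-5-enones. The ten-membered ring is formed not by cyclisation but by [3,3] ring expansion: C8–C9 forms and C1–C6 breaks in a chair transition state with the ring bonds C1–C2 and C6–C5 equatorial. This chair makes C1=C10 E, carries the cis ring alkene over as 4Z, and gives enolate 15 with C5 and C8 trans across C6=C7. C8 is created by suprafacial chirality transfer from C1, which becomes sp2: the silyl group, E on the vinyl terminus, sits equatorial and C8 is formed as 8β (9R in 16). C7 is set on quenching: allylic strain between the enolate oxygen and the silyl group keeps H8 eclipsed and holds the ring over one face of C6=C7, so acetic acid protonates C7 (kinetically preferred over C13) from the open face and C11 ends up β. The step needs 1,2-addition over enolisation, chair over boat and no β-elimination from 15; these are secured by low temperature, the trans-diequatorial alkenyl groups and carbon-bound silicon in place of oxygen at C8.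

Step 10
Reactants: 16 (2Z,4S,6E,9R,10S)-9-[benzyl(dimethyl)silyl]-4-[(tert-butyldimethylsilyl)oxy]-10-{3-[(2-methoxypropan-2-yl)oxy]prop-1-en-2-yl}-3,7-dimethylcyclodeca-2,6-dien-1-one
Product: 18 (1R,2Z,4S,6E,9R,10S)-9-[benzyl(dimethyl)silyl]-4-[(tert-butyldimethylsilyl)oxy]-10-(3-hydroxyprop-1-en-2-yl)-3,7-dimethylcyclodeca-2,6-dien-1-ol, via MOP-protected alcohol 17 (not isolated)
Conditions: NaBH4, CeCl3·7H2O, MeOH, −78 °C; then PPTS (cat.), 0 °C
Reagents that add atoms: none
Why: Luche 1,2-reduction; hydride should attack C6 from the outer face of the conformer inherited from 15, the same face that was protonated at C7, which is the net syn addition across the former enolate needed for the 6α-alcohol and a trans lactone. PPTS in the same methanol then cleaves the acetone ketal.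

Step 11
Reactants: 18 (1R,2Z,4S,6E,9R,10S)-9-[benzyl(dimethyl)silyl]-4-[(tert-butyldimethylsilyl)oxy]-10-(3-hydroxyprop-1-en-2-yl)-3,7-dimethylcyclodeca-2,6-dien-1-ol
Product: 19 (3aS,4R,6E,9S,10Z,11aR)-4-[benzyl(dimethyl)silyl]-9-[(tert-butyldimethylsilyl)oxy]-6,10-dimethyl-3-methylidene-3a,4,5,8,9,11a-hexahydrocyclodeca[b]furan-2(3H)-one
Conditions: TEMPO (cat.), PhI(OAc)2, CH2Cl2, rt
Reagents that add atoms: none
Why: Oxidative lactonisation of a 2-methylene-1,4-diol: the primary allylic alcohol is oxidised selectively, O6 traps the aldehyde as the lactol and this is oxidised on to the α-methylene-γ-lactone. O8 is still silicon, so only the 6,12-olide can form.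

Step 12
Reactants: 19 (3aS,4R,6E,9S,10Z,11aR)-4-[benzyl(dimethyl)silyl]-9-[(tert-butyldimethylsilyl)oxy]-6,10-dimethyl-3-methylidene-3a,4,5,8,9,11a-hexahydrocyclodeca[b]furan-2(3H)-one
Product: 21 (3aR,4R,6E,9S,10Z,11aR)-9-[(tert-butyldimethylsilyl)oxy]-4-hydroxy-6,10-dimethyl-3-methylidene-3a,4,5,8,9,11a-hexahydrocyclodeca[b]furan-2(3H)-one, via fluorosilane 20 (not isolated)
Conditions: Bu4NF, THF, 0 °C, 15 min; then KHCO3, 30% H2O2, MeOH, rt
Reagents that add atoms: hydrogen peroxide OO
Why: Tamao–Fleming oxidation of a benzyldimethylsilyl group: fluoride cleaves the benzyl–silicon bond, and buffered peroxide then shifts C8 from silicon to oxygen with retention, giving the 8β-alcohol. Short fluoride contact at 0 °C and bicarbonate buffering are chosen to spare the TBS ether and the methylene lactone.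

Step 13
Reactants: 22 methyl (2Z)-2-methylbut-2-enoate (methyl angelate)
Product: 23 (2Z)-2-methylbut-2-en-1-ol
Conditions: i-Bu2AlH, CH2Cl2, −78 °C
Reagents that add atoms: none
Why: 1,2-Reduction of the enoate to the allylic alcohol with the Z geometry kept.

Step 14
Reactants: 23 (2Z)-2-methylbut-2-en-1-ol
Product: 24 [(2R,3S)-2,3-dimethyloxiran-2-yl]methanol
Conditions: Ti(OiPr)4 (cat.), D-(−)-diethyl tartrate (cat.), t-BuOOH, 4 Å molecular sieves, CH2Cl2, −20 °C
Reagents that add atoms: tert-butyl hydroperoxide CC(C)(C)OO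
Why: Sharpless asymmetric epoxidation; the D-(−)-tartrate catalyst gives the 2R epoxy alcohol (the L-(+) ligand gives 2S in this substrate class), and the Z alkene fixes C3 as S.

Step 15
Reactants: 24 [(2R,3S)-2,3-dimethyloxiran-2-yl]methanol
Product: 25 (2S,3S)-2,3-dimethyloxirane-2-carboxylic acid
Conditions: TEMPO (cat.), PhI(OAc)2, MeCN/H2O, rt
Reagents that add atoms: water O
Why: Oxoammonium oxidation of the primary alcohol through the aldehyde hydrate to the acid without touching the oxirane; the C2 descriptor changes from R to S only through the change in substituent priority.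

Step 16
Reactants: 25 (2S,3S)-2,3-dimethyloxirane-2-carboxylic acid; 21 (3aR,4R,6E,9S,10Z,11aR)-9-[(tert-butyldimethylsilyl)oxy]-4-hydroxy-6,10-dimethyl-3-methylidene-3a,4,5,8,9,11a-hexahydrocyclodeca[b]furan-2(3H)-one
Product: 27 (3aR,4R,6E,9S,10Z,11aR)-9-[(tert-butyldimethylsilyl)oxy]-6,10-dimethyl-3-methylidene-2-oxo-2,3,3a,4,5,8,9,11a-octahydrocyclodeca[b]furan-4-yl (2S,3S)-2,3-dimethyloxirane-2-carboxylate, via mixed anhydride 26 (not isolated)
Conditions: 2,4,6-trichlorobenzoyl chloride, Et3N, THF, rt; then 21, DMAP, toluene, rt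
Reagents that add atoms: none
Why: Yamaguchi esterification, the standard way to acylate hindered secondary alcohols with α,α-disubstituted acids; the acid has no α-hydrogen, so it cannot epimerise, and O3 is silylated, so only O8 reacts.

Step 17
Reactants: 27 (3aR,4R,6E,9S,10Z,11aR)-9-[(tert-butyldimethylsilyl)oxy]-6,10-dimethyl-3-methylidene-2-oxo-2,3,3a,4,5,8,9,11a-octahydrocyclodeca[b]furan-4-yl (2S,3S)-2,3-dimethyloxirane-2-carboxylate
Product: 28 (1R,3S,6R,7R,8R,10R)-3β-[(tert-butyldimethylsilyl)oxy]-1β,10α-epoxy-8β-{[(2S,3S)-2,3-dimethyloxiran-2-yl]carbonyloxy}germacra-4Z,11(13)-dien-12,6α-olide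
Conditions: mCPBA, NaHCO3, CH2Cl2, 0 °C
Reagents that add atoms: 3-chloroperbenzoic acid OOC(=O)c1cccc(Cl)c1
Why: Prilezhaev epoxidation: C1=C10 is the only electron-rich, unhindered alkene (C4=C5 lies between two allylic C–O bonds, C11=C13 is conjugated). Peracid should attack its outer face in the usual germacranolide conformer with C14 on the β face, giving the trans 1β,10α (1R,10R) oxirane.

Step 18
Reactants: 28 (1R,3S,6R,7R,8R,10R)-3β-[(tert-butyldimethylsilyl)oxy]-1β,10α-epoxy-8β-{[(2S,3S)-2,3-dimethyloxiran-2-yl]carbonyloxy}germacra-4Z,11(13)-dien-12,6α-olide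
Product: 29 (1R,3S,6R,7R,8R,10R)-3β-hydroxy-1β,10α-epoxy-8β-{[(2S,3S)-2,3-dimethyloxiran-2-yl]carbonyloxy}germacra-4Z,11(13)-dien-12,6α-olide (target)
Conditions: HF·pyridine, pyridine, THF, 0 °C
Reagents that add atoms: none
Why: Buffered fluoride cleavage of the secondary silyl ether, under conditions that should leave both oxiranes, the ester and the methylene lactone intact; no stereocentre is involved.

## Compound list

1 | (S)-(+)-carvone | CC(=C)[C@H]1CC=C(C)C(=O)C1 | starting material
2 | (1S,4S,6S)-1-methyl-4-(prop-1-en-2-yl)-7-oxabicyclo[4.1.0]heptan-2-one | CC(=C)[C@H]1C[C@@H]2O[C@]2(C)C(=O)C1 | intermediate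
3 | (1S,5R)-2-methyl-5-(prop-1-en-2-yl)cyclohex-2-en-1-ol (trans-carveol) | CC(=C)[C@H]1C[C@H](O)C(C)=CC1 | intermediate
4 | tert-butyldimethyl{[(1S,5R)-2-methyl-5-(prop-1-en-2-yl)cyclohex-2-en-1-yl]oxy}silane | CC(=C)[C@H]1C[C@H](O[Si](C)(C)C(C)(C)C)C(C)=CC1 | intermediate
5 | (4S,6R)-4-[(tert-butyldimethylsilyl)oxy]-3-methyl-6-(prop-1-en-2-yl)cyclohex-2-en-1-one | CC(=C)[C@H]1C[C@H](O[Si](C)(C)C(C)(C)C)C(C)=CC1=O | intermediate
6 | benzylchlorodimethylsilane | C[Si](C)(Cl)Cc1ccccc1 | starting material
7 | ethynylmagnesium bromide | C#C[Mg]Br | starting material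
8 | benzyl(ethynyl)dimethylsilane | C#C[Si](C)(C)Cc1ccccc1 | intermediate
9 | 2-bromoprop-2-en-1-ol | OCC(Br)=C | starting material
10 | 2-bromo-3-[(2-methoxypropan-2-yl)oxy]prop-1-ene | COC(C)(C)OCC(Br)=C | intermediate
11 | benzyl(3-{[(2-methoxypropan-2-yl)oxy]methyl}but-3-en-1-yn-1-yl)dimethylsilane | COC(C)(C)OCC(=C)C#C[Si](C)(C)Cc1ccccc1 | intermediate
12 | benzyl[(1E)-3-{[(2-methoxypropan-2-yl)oxy]methyl}-2-(tributylstannyl)buta-1,3-dien-1-yl]dimethylsilane | C=C(COC(C)(C)OC)/C([Sn](CCCC)(CCCC)CCCC)=C\[Si](C)(C)Cc1ccccc1 | intermediate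
13 | [(1Z)-1-[benzyl(dimethyl)silyl]-3-{[(2-methoxypropan-2-yl)oxy]methyl}buta-1,3-dien-2-yl]lithium | C=C(COC(C)(C)OC)/C([Li])=C\[Si](C)(C)Cc1ccccc1 | intermediate
14 | (1R,4S,6R)-1-[(1E)-1-[benzyl(dimethyl)silyl]-3-{[(2-methoxypropan-2-yl)oxy]methyl}buta-1,3-dien-2-yl]-4-[(tert-butyldimethylsilyl)oxy]-3-methyl-6-(prop-1-en-2-yl)cyclohex-2-en-1-ol | CC(=C)[C@H]1C[C@H](O[Si](C)(C)C(C)(C)C)C(C)=C[C@]1(O)/C(C(=C)COC(C)(C)OC)=C/[Si](C)(C)Cc1ccccc1 | intermediate
15 | potassium enolate of 16 (O–C6=C7, C5 and C8 trans across it) | [O-]/C1=C(/C(=C)COC(C)(C)OC)[C@H]([Si](C)(C)Cc2ccccc2)C/C(C)=C/C[C@H](O[Si](C)(C)C(C)(C)C)/C(C)=C\1.[K+] | intermediate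
16 | (2Z,4S,6E,9R,10S)-9-[benzyl(dimethyl)silyl]-4-[(tert-butyldimethylsilyl)oxy]-10-{3-[(2-methoxypropan-2-yl)oxy]prop-1-en-2-yl}-3,7-dimethylcyclodeca-2,6-dien-1-one | O=C1/C=C(/C)[C@@H](O[Si](C)(C)C(C)(C)C)C/C=C(C)/C[C@@H]([Si](C)(C)Cc2ccccc2)[C@H]1C(=C)COC(C)(C)OC | intermediate
17 | (1R,2Z,4S,6E,9R,10S)-9-[benzyl(dimethyl)silyl]-4-[(tert-butyldimethylsilyl)oxy]-10-{3-[(2-methoxypropan-2-yl)oxy]prop-1-en-2-yl}-3,7-dimethylcyclodeca-2,6-dien-1-ol | O[C@@H]1/C=C(/C)[C@@H](O[Si](C)(C)C(C)(C)C)C/C=C(C)/C[C@@H]([Si](C)(C)Cc2ccccc2)[C@H]1C(=C)COC(C)(C)OC | intermediate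
18 | (1R,2Z,4S,6E,9R,10S)-9-[benzyl(dimethyl)silyl]-4-[(tert-butyldimethylsilyl)oxy]-10-(3-hydroxyprop-1-en-2-yl)-3,7-dimethylcyclodeca-2,6-dien-1-ol | O[C@@H]1/C=C(/C)[C@@H](O[Si](C)(C)C(C)(C)C)C/C=C(C)/C[C@@H]([Si](C)(C)Cc2ccccc2)[C@H]1C(=C)CO | intermediate
19 | (3aS,4R,6E,9S,10Z,11aR)-4-[benzyl(dimethyl)silyl]-9-[(tert-butyldimethylsilyl)oxy]-6,10-dimethyl-3-methylidene-3a,4,5,8,9,11a-hexahydrocyclodeca[b]furan-2(3H)-one | C=C1C(=O)O[C@@H]2/C=C(/C)[C@@H](O[Si](C)(C)C(C)(C)C)C/C=C(C)/C[C@@H]([Si](C)(C)Cc3ccccc3)[C@@H]12 | intermediate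
20 | (3aS,4R,6E,9S,10Z,11aR)-9-[(tert-butyldimethylsilyl)oxy]-4-[fluoro(dimethyl)silyl]-6,10-dimethyl-3-methylidene-3a,4,5,8,9,11a-hexahydrocyclodeca[b]furan-2(3H)-one | C=C1C(=O)O[C@@H]2/C=C(/C)[C@@H](O[Si](C)(C)C(C)(C)C)C/C=C(C)/C[C@@H]([Si](C)(C)F)[C@@H]12 | intermediate
21 | (3aR,4R,6E,9S,10Z,11aR)-9-[(tert-butyldimethylsilyl)oxy]-4-hydroxy-6,10-dimethyl-3-methylidene-3a,4,5,8,9,11a-hexahydrocyclodeca[b]furan-2(3H)-one | C=C1C(=O)O[C@@H]2/C=C(/C)[C@@H](O[Si](C)(C)C(C)(C)C)C/C=C(C)/C[C@@H](O)[C@@H]12 | intermediate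
22 | methyl (2Z)-2-methylbut-2-enoate (methyl angelate) | C/C=C(/C)C(=O)OC | starting material
23 | (2Z)-2-methylbut-2-en-1-ol | C/C=C(/C)CO | intermediate
24 | [(2R,3S)-2,3-dimethyloxiran-2-yl]methanol | OC[C@@]1(C)O[C@H]1C | intermediate
25 | (2S,3S)-2,3-dimethyloxirane-2-carboxylic acid | OC(=O)[C@@]1(C)O[C@H]1C | intermediate
26 | (2S,3S)-2,3-dimethyloxirane-2-carboxylic 2,4,6-trichlorobenzoic anhydride | O=C(OC(=O)[C@@]1(C)O[C@H]1C)c1c(Cl)cc(Cl)cc1Cl | intermediate
27 | (3aR,4R,6E,9S,10Z,11aR)-9-[(tert-butyldimethylsilyl)oxy]-6,10-dimethyl-3-methylidene-2-oxo-2,3,3a,4,5,8,9,11a-octahydrocyclodeca[b]furan-4-yl (2S,3S)-2,3-dimethyloxirane-2-carboxylate | C=C1C(=O)O[C@@H]2/C=C(/C)[C@@H](O[Si](C)(C)C(C)(C)C)C/C=C(C)/C[C@@H](OC(=O)[C@@]3(C)O[C@H]3C)[C@@H]12 | intermediate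
28 | (1R,3S,6R,7R,8R,10R)-3β-[(tert-butyldimethylsilyl)oxy]-1β,10α-epoxy-8β-{[(2S,3S)-2,3-dimethyloxiran-2-yl]carbonyloxy}germacra-4Z,11(13)-dien-12,6α-olide | C=C1C(=O)O[C@@H]2/C=C(/C)[C@@H](O[Si](C)(C)C(C)(C)C)C[C@H]3O[C@]3(C)C[C@@H](OC(=O)[C@@]3(C)O[C@H]3C)[C@@H]12 | intermediate
29 | (1R,3S,6R,7R,8R,10R)-3β-hydroxy-1β,10α-epoxy-8β-{[(2S,3S)-2,3-dimethyloxiran-2-yl]carbonyloxy}germacra-4Z,11(13)-dien-12,6α-olide | C=C1C(=O)O[C@@H]2/C=C(/C)[C@@H](O)C[C@H]3O[C@]3(C)C[C@@H](OC(=O)[C@@]3(C)O[C@H]3C)[C@@H]12 | target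

## Step count and least certain steps

Total: 18 steps. Longest linear sequence: 11 steps from (S)-carvone (steps 1–4, 9–12, 16–18).

**Step 9 (key step).** Three processes could spoil it. The dienyllithium may deprotonate C1 of 5 instead of adding to the carbonyl. Addition to the other carbonyl face would give a cis-divinyl alkoxide that rearranges through a boat and scrambles C8 and the C1=C10 geometry. The β,γ-unsaturated ketone may epimerise at C7 or move C11=C13 into conjugation during the quench. The fallback separates ring expansion from introduction of the side chain. It sets out from 5 and 8. Hydrozirconation of 8 with Cp2Zr(H)Cl and iodination gives benzyl[(E)-2-iodoethenyl]dimethylsilane F1. Exchange with t-BuLi and addition to 5 gives (1R,4S,6R)-1-{(E)-2-[benzyl(dimethyl)silyl]ethenyl}-4-[(tert-butyldimethylsilyl)oxy]-3-methyl-6-(prop-1-en-2-yl)cyclohex-2-en-1-ol F2, which is isolated so that a minor diastereomer can be removed. KH/18-crown-6 rearranges it to (2Z,4S,6E,9R)-9-[benzyl(dimethyl)silyl]-4-[(tert-butyldimethylsilyl)oxy]-3,7-dimethylcyclodeca-2,6-dien-1-one F3, which has no C7 stereocentre to lose. Palladium-catalysed α-alkenylation of its enolate with bromide 10 (Pd2(dba)3, P(t-Bu)3, LiN(SiMe3)2) then gives the lithium analogue of enolate 15, and the same cold acetic acid quench returns the route to 16.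

**Step 8.** Tin may be delivered to the silicon-bearing carbon, or mixed regioisomers may form on the conjugated enyne, which would put silicon axial (or on the wrong carbon) in step 9. The fallback builds the vinylsilane geometry on the carbinol instead. It sets out from 5, 8 and 10. The lithium acetylide of 8 (n-BuLi) adds to 5 to give (1R,4S,6R)-1-{[benzyl(dimethyl)silyl]ethynyl}-4-[(tert-butyldimethylsilyl)oxy]-3-methyl-6-(prop-1-en-2-yl)cyclohex-2-en-1-ol F4. Alkoxide-directed anti-carbomagnesiation with {3-[(2-methoxypropan-2-yl)oxy]prop-1-en-2-yl}magnesium bromide F5 (from 10 and Mg, CuI cat.) places C11 on C7 and magnesium on the silicon-bearing carbon trans to it. Protonation gives 14, where the route is rejoined before the KH/18-crown-6 stage of step 9.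

**Step 10.** Hydride may be delivered to the other face of the C6 carbonyl if a carbonyl-inside conformer reacts, giving the 6-epimer and hence a cis lactone. The fallback corrects C6 by substitution rather than by reagent choice. It sets out from 16. The reduction is stopped before the PPTS treatment and the (1S)-epimer of 17, (1S,2Z,4S,6E,9R,10S)-9-[benzyl(dimethyl)silyl]-4-[(tert-butyldimethylsilyl)oxy]-10-{3-[(2-methoxypropan-2-yl)oxy]prop-1-en-2-yl}-3,7-dimethylcyclodeca-2,6-dien-1-ol F6, is isolated. Mitsunobu inversion (PPh3, diisopropyl azodicarboxylate, 4-nitrobenzoic acid) gives the (1R)-4-nitrobenzoate of 17, F7. Methanolysis (K2CO3, MeOH) returns the route to 17, which is treated with PPTS as in step 10.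

**Step 12.** Peroxide or methoxide may add to the methylene lactone, the lactone may migrate to the freed O8 under the basic conditions, or the TBS ether may be lost early. The fallback masks the Michael acceptor. It sets out from 19. Conjugate addition of Me2NH gives the 11,13-dihydro-13-(dimethylamino) adduct of 19, F8. The same fluoride/peroxide sequence gives the 11,13-dihydro-13-(dimethylamino) adduct of 21, F9. Quaternisation with MeI and elimination with NaHCO3 restores the methylene group and returns the route to 21.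

**Step 17.** Peracid may attack the other face of C1=C10 if the conformer with C14 turned to the α face reacts, or C4=C5 may be epoxidised as well. The fallback changes the control element from conformation to a directing group. It sets out from 21. The free homoallylic 8β-hydroxyl directs VO(acac)2/t-BuOOH to C1=C10, giving 3β-[(tert-butyldimethylsilyl)oxy]-1β,10α-epoxy-8β-hydroxygermacra-4Z,11(13)-dien-12,6α-olide F10. Yamaguchi esterification with 25 (through 26) then returns the route to 28.

## Further compounds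

F1 | step 9 | benzyl[(E)-2-iodoethenyl]dimethylsilane | I/C=C/[Si](C)(C)Cc1ccccc1
F2 | step 9 | (1R,4S,6R)-1-{(E)-2-[benzyl(dimethyl)silyl]ethenyl}-4-[(tert-butyldimethylsilyl)oxy]-3-methyl-6-(prop-1-en-2-yl)cyclohex-2-en-1-ol | CC(=C)[C@H]1C[C@H](O[Si](C)(C)C(C)(C)C)C(C)=C[C@]1(O)/C=C/[Si](C)(C)Cc1ccccc1
F3 | step 9 | (2Z,4S,6E,9R)-9-[benzyl(dimethyl)silyl]-4-[(tert-butyldimethylsilyl)oxy]-3,7-dimethylcyclodeca-2,6-dien-1-one | O=C1/C=C(/C)[C@@H](O[Si](C)(C)C(C)(C)C)C/C=C(C)/C[C@@H]([Si](C)(C)Cc2ccccc2)C1
F4 | step 8 | (1R,4S,6R)-1-{[benzyl(dimethyl)silyl]ethynyl}-4-[(tert-butyldimethylsilyl)oxy]-3-methyl-6-(prop-1-en-2-yl)cyclohex-2-en-1-ol | CC(=C)[C@H]1C[C@H](O[Si](C)(C)C(C)(C)C)C(C)=C[C@]1(O)C#C[Si](C)(C)Cc1ccccc1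
F5 | step 8 | {3-[(2-methoxypropan-2-yl)oxy]prop-1-en-2-yl}magnesium bromide | COC(C)(C)OCC(=C)[Mg]Br
F6 | step 10 | (1S,2Z,4S,6E,9R,10S)-9-[benzyl(dimethyl)silyl]-4-[(tert-butyldimethylsilyl)oxy]-10-{3-[(2-methoxypropan-2-yl)oxy]prop-1-en-2-yl}-3,7-dimethylcyclodeca-2,6-dien-1-ol | O[C@H]1/C=C(/C)[C@@H](O[Si](C)(C)C(C)(C)C)C/C=C(C)/C[C@@H]([Si](C)(C)Cc2ccccc2)[C@H]1C(=C)COC(C)(C)OC
F7 | step 10 | (1R,2Z,4S,6E,9R,10S)-9-[benzyl(dimethyl)silyl]-4-[(tert-butyldimethylsilyl)oxy]-10-{3-[(2-methoxypropan-2-yl)oxy]prop-1-en-2-yl}-3,7-dimethylcyclodeca-2,6-dien-1-yl 4-nitrobenzoate | O=C(O[C@@H]1/C=C(/C)[C@@H](O[Si](C)(C)C(C)(C)C)C/C=C(C)/C[C@@H]([Si](C)(C)Cc2ccccc2)[C@H]1C(=C)COC(C)(C)OC)c1ccc(cc1)[N+](=O)[O-]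
F8 | step 12 | 11,13-dihydro-13-(dimethylamino) adduct of 19 (C11 epimers) | CN(C)CC1C(=O)O[C@@H]2/C=C(/C)[C@@H](O[Si](C)(C)C(C)(C)C)C/C=C(C)/C[C@@H]([Si](C)(C)Cc3ccccc3)[C@@H]12
F9 | step 12 | 11,13-dihydro-13-(dimethylamino) adduct of 21 (C11 epimers) | CN(C)CC1C(=O)O[C@@H]2/C=C(/C)[C@@H](O[Si](C)(C)C(C)(C)C)C/C=C(C)/C[C@@H](O)[C@@H]12
F10 | step 17 | 3β-[(tert-butyldimethylsilyl)oxy]-1β,10α-epoxy-8β-hydroxygermacra-4Z,11(13)-dien-12,6α-olide | C=C1C(=O)O[C@@H]2/C=C(/C)[C@@H](O[Si](C)(C)C(C)(C)C)C[C@H]3O[C@]3(C)C[C@@H](O)[C@@H]12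
A1 | alternative 1 | methyl (2Z,4R,6E,9S,10Z)-2-(bromomethyl)-4,9-bis[(tert-butyldimethylsilyl)oxy]-6,10-dimethyl-12-oxododeca-2,6,10-trienoate | O=C/C=C(/C)[C@@H](O[Si](C)(C)C(C)(C)C)C/C=C(C)/C[C@@H](O[Si](C)(C)C(C)(C)C)/C=C(\CBr)C(=O)OC
A2 | alternative 2 | (4S,5R)-4-{(1R,3E,6S)-1,6-bis[(tert-butyldimethylsilyl)oxy]-3,7-dimethylocta-3,7-dien-1-yl}-5-ethenyl-3-methylideneoxolan-2-one | C=C[C@H]1OC(=O)C(=C)[C@@H]1[C@H](O[Si](C)(C)C(C)(C)C)C/C(C)=C/C[C@H](O[Si](C)(C)C(C)(C)C)C(C)=C
A3 | alternative 3 | methyl 2-[(3E,6R,7R)-6-[(tert-butyldimethylsilyl)oxy]-4,10-dimethyl-11-oxabicyclo[6.2.1]undeca-1(10),3,8-trien-7-yl]acetate | Cc1cc2oc1C/C=C(C)/C[C@@H](O[Si](C)(C)C(C)(C)C)[C@H]2CC(=O)OC
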